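Reagent leaves for the dormant form faster than it makes product from a bare start, 0.0343 h⁻¹ against 0.00153 h⁻¹, so your hunch that equal charges must give equal flasks needs a reckoning before any quick number.

common to all: time 8.0 d

| run | substrate | reagent | remark |
|---|---|---|---|
| grey | 20 mM (fed, over 40 h) | 0.800 equiv | all else is in the flask from the start; the feed brings no volume worth counting |
| blue | 20 mM | 0.800 equiv (fed, over 40 h) | all else is in the flask from the start; the feed brings no volume worth counting |
| red | 20 mM | 0.800 equiv | everything together at the start |

- the flask with the highest amount of product, in percent of the substrate charged ("all alike" if they lie within 1.5 percentage points) (grey / blue / red / all alike)
- final product, as a percentage of the substrate charged, in grey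
- final product, as a percentage of the substrate charged, in blue
- final product, as a percentage of the substrate charged, in red

Once product stands, reagent has a second exit, and both exits are pseudo-first-order in reagent. Dividing the rate through product by the rate into the dormant form lets time drop out. The ratio is the product fraction times the substrate fraction, over the crossover fraction 24.2%, which is the dormancy constant divided by the autocatalytic constant and the squared substrate charge. With substrate near its charge, that is the product level at which reagent takes either exit equally.

Red starts from a seed of 1.07%, the uncatalysed constant over the autocatalytic constant and the charge, which adds to product in the growth law. Its fresh reagent, decaying at the dormancy constant, multiplies seed plus product by the exponential of the reagent fraction over the crossover fraction, 3.31. This first pass holds substrate at its charge and counts neither the return from the dormant form nor the reagent spent on product, so its 28.4% for red is a rough mark for comparing flasks, not a yield. Blue's portions of reagent each meet full substrate, so blue should trail red by a lag. Grey's reagent has a forward half-life of 20.2 h, shorter than the feed, and by then substrate stands at 0.505 of its charge. That share of the exponent gives grey about 4.65%, below crossover. The reckoning stops at an order, red, blue, grey, without final figures.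

The forecast put red first, at 45%, with blue at 42% and grey at 33%, noting that “Autocatalysis starts while the reagent is still fresh”. The simulation gives 46.0% in red, 42.6% in blue and 33.6% in grey.

    reagent ⇌ dormant form (K1 = 3.4, k1 = 0.0343 h⁻¹)
    substrate + reagent + product → 2 product (k2 = 355 M⁻² h⁻¹)
    substrate + reagent → product (k3 = 0.0763 M⁻¹ h⁻¹)

Striking out the turning of reagent into dormant form, both ways, shrinks the gap between red and grey from 12 percentage points to 0.39 points, the largest single effect tried. After 4.00 d, the ratio of the two exits, reckoned with the substrate then standing, is 0.806 in red against 0.421 in grey. The flask like grey but with 1.40 equiv of reagent raises the reagent fraction over crossover from 3.31 to 5.79, and it ends at 74.2% product.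

(The constants used here are those of an exercise.)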